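The dihydropyran ring is cut at C4–C4a and O1–C2, taking a five-carbon unit off a 5-substituted resorcinol. The key step exploits that, in the chroman benzene ring, C4a lies para to the C7 hydroxyl and next to C8a–O1. The unit is parked as a prenyl ether on O7, travels by a Claisen–Cope relay to C4a, and acid in the same flask closes O1 onto the tertiary carbon. The precursor is 3-ethynyl-5-(prenyloxy)phenol. Its alkyne later builds the benzofuran by Sonogashira annulation. A second Claisen shift, para-blocked by C3a, places the 1,1-dimethylallyl group on benzofuran C7.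

Key step: step 3

Remark: the locants O1, C2, C3, C4, C4a, C5 to C8 and C8a are those of the chroman ring of the target and are used for the same atoms in its precursors. Benzofuran locants are marked as such. Prenyl means 3-methylbut-2-en-1-yl. The target has no stereocentre.

Step 1
Reactants: 1 3,5-dihydroxybenzaldehyde; 2 prenyl bromide (1-bromo-3-methylbut-2-ene)
Product: 3 3-hydroxy-5-[(3-methylbut-2-en-1-yl)oxy]benzaldehyde
Conditions: 1 (1.5 equiv), 2 (1.0 equiv), K2CO3 (1.1 equiv), DMF, 0 °C to rt
Reagents that add atoms: none
Why: Williamson etherification; the two hydroxyls of 1 are equivalent, so a deficit of the allylic bromide should give mainly the monoether beside separable diether and recovered 1, and the formyl group keeps the ring too electron-poor for C-alkylation.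

Step 2
Reactants: 3 3-hydroxy-5-[(3-methylbut-2-en-1-yl)oxy]benzaldehyde
Product: 4 3-ethynyl-5-[(3-methylbut-2-en-1-yl)oxy]phenol
Conditions: Ohira–Bestmann reagent (1.3 equiv), K2CO3 (2.5 equiv), MeOH, 0 °C to rt
Reagents that add atoms: dimethyl (1-diazo-2-oxopropyl)phosphonate, CC(=O)C(=[N+]=[N-])P(=O)(OC)OC
Why: Ohira–Bestmann (Seyferth–Gilbert) homologation; methanolysis of the reagent frees the diazomethylphosphonate anion, which turns the non-enolisable aryl aldehyde into the terminal alkyne, while the phenoxide (meta to the formyl group, hence not conjugated with it) and the prenyl ether are left untouched.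

Step 3
Reactants: 4 3-ethynyl-5-[(3-methylbut-2-en-1-yl)oxy]phenol
Product: 7 5-ethynyl-2,2-dimethylchroman-7-ol, via ortho-dienone 5 (not isolated), via 4-prenylresorcinol 6 (not isolated)
Conditions: 1,2-dichlorobenzene (0.02 M, degassed, base-washed sealed tube), 185 °C; then 40 °C, p-TsOH·H2O (10 mol %), same flask
Reagents that add atoms: none
Why: At 185 °C an aromatic Claisen [3,3] shift moves the CMe2 end of the prenyl group from O7 to an ortho carbon (drawn for C6 in 5), and the crowded dienone relays it by a Cope [3,3] shift, now with its CH2 end, to C4a, the only carbon para to O7, so that tautomerisation gives 6 with the C4–C4a bond made and the C7 hydroxyl set free. p-TsOH added to the same flask then protonates the trisubstituted alkene at C3 and the adjacent phenol oxygen O1 traps the tertiary cation at C2, a Markovnikov 6-endo-trig hydroalkoxylation that closes the dihydropyran ring. The closest known reaction types are the tandem para-Claisen–Cope rearrangement of aryl prenyl ethers that still carry ortho hydrogens and the acid cyclisation of ortho-prenylphenols to 2,2-dimethylchromans. The selectivity needed is attack at the ring carbon between the ethynyl-bearing C5 and C8a and not at C8 between the two oxygens, which cationic prenylation of a 5-substituted resorcinol does not secure; here the two suprafacial shifts can only end para to O7, both possible ortho-dienones (C6 or C8) converge on C4a, and only O1 sits next to the prenyl group in 6, so a single chroman can form. The competing tautomerisation of 5 to an ortho-(1,1-dimethylallyl)phenol is bimolecular and is held back by high dilution in an aprotic, non-basic solvent, while the slim ethynyl group keeps C6 and C4a open. No stereocentre is created.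

Step 4
Reactants: 8 phloroglucinol (benzene-1,3,5-triol); 9 prenol (3-methylbut-2-en-1-ol)
Product: 10 5-[(3-methylbut-2-en-1-yl)oxy]benzene-1,3-diol
Conditions: 8 (3 equiv), 9 (1 equiv), PPh3, DIAD, THF, 0 °C to rt
Reagents that add atoms: none
Why: Mitsunobu etherification; the three hydroxyls of 8 are equivalent, activation of the allylic alcohol as its oxyphosphonium salt under neutral conditions favours O-alkylation over the C-alkylation that phloroglucinolate salts show with prenyl halides, and the excess of 8 limits double etherification.

Step 5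
Reactants: 10 5-[(3-methylbut-2-en-1-yl)oxy]benzene-1,3-diol
Product: 11 2-iodo-5-[(3-methylbut-2-en-1-yl)oxy]benzene-1,3-diol
Conditions: I2 (1.0 equiv), NaHCO3 (1.1 equiv), THF/H2O, 0 °C
Reagents that add atoms: iodine, [I][I]
Why: Electrophilic aromatic iodination of a phenolate; as resorcinol does under the same conditions, the ring should take up iodine at the least crowded carbon between the two free hydroxyls (para to the ether oxygen), and the phloroglucinol-type ring should consume the single equivalent of iodine far faster than the trisubstituted alkene.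

Step 6
Reactants: 7 5-ethynyl-2,2-dimethylchroman-7-ol; 11 2-iodo-5-[(3-methylbut-2-en-1-yl)oxy]benzene-1,3-diol
Product: 13 2-(7-hydroxy-2,2-dimethylchroman-5-yl)-6-[(3-methylbut-2-en-1-yl)oxy]benzofuran-4-ol, via diarylalkyne 12 (not isolated)
Conditions: PdCl2(PPh3)2 (5 mol %), CuI (10 mol %), Et3N, DMF, 60 °C, argon
Reagents that add atoms: none
Why: Domino Sonogashira coupling and 5-endo-dig cycloisomerisation; the aryl iodide couples with the terminal alkyne to give 12, in which either of the two equivalent ortho hydroxyls adds to the metal-activated triple bond to close the furan ring while the other becomes the benzofuran C4 hydroxyl, and the tertiary amine offers no soft nucleophile that would let zerovalent palladium strip the prenyl ether.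

Step 7
Reactants: 13 2-(7-hydroxy-2,2-dimethylchroman-5-yl)-6-[(3-methylbut-2-en-1-yl)oxy]benzofuran-4-ol
Product: 15 target, 2-(7-hydroxy-2,2-dimethylchroman-5-yl)-7-(2-methylbut-3-en-2-yl)benzofuran-4,6-diol, via C7-dienone 14 (not isolated)
Conditions: N,N-diethylaniline, 175 °C, argon, stopped when 13 is consumed
Reagents that add atoms: none
Why: Aromatic Claisen rearrangement; the [3,3] shift of the 6-O-prenyl group should deliver its CMe2 end to benzofuran C7 because dienone 14 keeps the furan sextet whereas attack at C5 would break it, the para carbon C3a is a ring-fusion carbon so no Cope relay can follow, tautomerisation gives the 6-hydroxy-7-(1,1-dimethylallyl) pattern, and the amine solvent buffers traces of acid that would cyclise the product.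

Compound list
1 | 3,5-dihydroxybenzaldehyde | O=Cc1cc(O)cc(O)c1 | starting material
2 | prenyl bromide (1-bromo-3-methylbut-2-ene) | CC(C)=CCBr | starting material
3 | 3-hydroxy-5-[(3-methylbut-2-en-1-yl)oxy]benzaldehyde | O=Cc1cc(O)cc(OCC=C(C)C)c1 | intermediate
4 | 3-ethynyl-5-[(3-methylbut-2-en-1-yl)oxy]phenol | C#Cc1cc(O)cc(OCC=C(C)C)c1 | intermediate
5 | ortho-dienone, 5-ethynyl-3-hydroxy-6-(2-methylbut-3-en-2-yl)cyclohexa-2,4-dien-1-one (racemic, transient) | C#CC1=CC(O)=CC(=O)C1C(C)(C)C=C | intermediate
6 | 5-ethynyl-4-(3-methylbut-2-en-1-yl)benzene-1,3-diol | C#Cc1cc(O)cc(O)c1CC=C(C)C | intermediate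
7 | 5-ethynyl-2,2-dimethylchroman-7-ol | C#Cc1cc(O)cc2c1CCC(C)(C)O2 | intermediate
8 | phloroglucinol (benzene-1,3,5-triol) | Oc1cc(O)cc(O)c1 | starting material
9 | prenol (3-methylbut-2-en-1-ol) | CC(C)=CCO | starting material
10 | 5-[(3-methylbut-2-en-1-yl)oxy]benzene-1,3-diol | CC(C)=CCOc1cc(O)cc(O)c1 | intermediate
11 | 2-iodo-5-[(3-methylbut-2-en-1-yl)oxy]benzene-1,3-diol | CC(C)=CCOc1cc(O)c(I)c(O)c1 | intermediate
12 | 2-[(7-hydroxy-2,2-dimethylchroman-5-yl)ethynyl]-5-[(3-methylbut-2-en-1-yl)oxy]benzene-1,3-diol | CC(C)=CCOc1cc(O)c(C#Cc2cc(O)cc3c2CCC(C)(C)O3)c(O)c1 | intermediate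
13 | 2-(7-hydroxy-2,2-dimethylchroman-5-yl)-6-[(3-methylbut-2-en-1-yl)oxy]benzofuran-4-ol | CC(C)=CCOc1cc(O)c2cc(-c3cc(O)cc4c3CCC(C)(C)O4)oc2c1 | intermediate
14 | C7-dienone, 4-hydroxy-2-(7-hydroxy-2,2-dimethylchroman-5-yl)-7-(2-methylbut-3-en-2-yl)benzofuran-6(7H)-one (racemic, transient) | C=CC(C)(C)C1C(=O)C=C(O)c2cc(-c3cc(O)cc4c3CCC(C)(C)O4)oc21 | intermediate
15 | 2-(7-hydroxy-2,2-dimethylchroman-5-yl)-7-(2-methylbut-3-en-2-yl)benzofuran-4,6-diol | C=CC(C)(C)c1c(O)cc(O)c2cc(-c3cc(O)cc4c3CCC(C)(C)O4)oc12 | target

Total step count: 7. Longest linear sequence: 5 steps (steps 1, 2, 3, 6 and 7).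

Steps most likely to fail

Step 3. The relay may stop halfway, because the ortho-dienone can tautomerise before the Cope shift. The ether may also lose isoprene on heating, or the terminal alkyne may oligomerise at 185 °C. The fallback fixes the site of the new C–C bond with a halogen instead of a sigmatropic relay. It sets out from 1.
- NBS in MeCN at 0 °C should brominate para to one hydroxyl and ortho to the other, giving 2-bromo-3,5-dihydroxybenzaldehyde F1.
- A Heck reaction with 2-methylbut-3-en-2-ol (Pd(OAc)2, P(o-tol)3, Et3N, DMF, 100 °C) should give (E)-3,5-dihydroxy-2-(3-hydroxy-3-methylbut-1-en-1-yl)benzaldehyde F2.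
- p-TsOH added to the same flask should cyclodehydrate F2 through its allyl cation to 7-hydroxy-2,2-dimethyl-2H-chromene-5-carbaldehyde F3.
- H2 over Pd/C in EtOAc saturates the C3=C4 bond to give 7-hydroxy-2,2-dimethylchroman-5-carbaldehyde F4.
- The conditions of step 2 convert F4 into 7, where the route is rejoined.

Step 7. The freshly formed ortho-(1,1-dimethylallyl)phenol may react further at the reaction temperature. Possible paths are abnormal Claisen isomerisation and ring closure of the 6-hydroxyl onto the vinyl group. The ether may also lose isoprene. The fallback masks the phenol at the moment it forms. It sets out from 13.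
- Ac2O and pyridine give 2-(7-acetoxy-2,2-dimethylchroman-5-yl)-6-(prenyloxy)benzofuran-4-yl acetate F5.
- Heating F5 in N,N-diethylaniline with Ac2O and NaOAc lets the rearranged phenol be acetylated as it appears, giving the triacetate of the target F6.
- K2CO3 in MeOH at rt removes the three acetates and returns to 15.

Step 5. Iodine may enter beside the ether oxygen instead of between the hydroxyls. A second iodination may follow, or iodine may add to the alkene. The fallback reverses the order of events, so that iodination meets neither an alkene nor a regiochemical choice. It sets out from 8.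
- I2 and NaHCO3 in THF/H2O at 0 °C give 2-iodobenzene-1,3,5-triol F7.
- Mitsunobu etherification of F7 with 9 (PPh3, DIAD, THF) should occur at the only hydroxyl not flanked by iodine, and returns to 11.

Further compounds
F1 | step 3 | 2-bromo-3,5-dihydroxybenzaldehyde | O=Cc1cc(O)cc(O)c1Br
F2 | step 3 | (E)-3,5-dihydroxy-2-(3-hydroxy-3-methylbut-1-en-1-yl)benzaldehyde | O=Cc1cc(O)cc(O)c1/C=C/C(C)(C)O
F3 | step 3 | 7-hydroxy-2,2-dimethyl-2H-chromene-5-carbaldehyde | O=Cc1cc(O)cc2c1C=CC(C)(C)O2
F4 | step 3 | 7-hydroxy-2,2-dimethylchroman-5-carbaldehyde | O=Cc1cc(O)cc2c1CCC(C)(C)O2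
F5 | step 7 | 2-(7-acetoxy-2,2-dimethylchroman-5-yl)-6-(prenyloxy)benzofuran-4-yl acetate | CC(C)=CCOc1cc(OC(C)=O)c2cc(-c3cc(OC(C)=O)cc4c3CCC(C)(C)O4)oc2c1
F6 | step 7 | triacetate of the target | C=CC(C)(C)c1c(OC(C)=O)cc(OC(C)=O)c2cc(-c3cc(OC(C)=O)cc4c3CCC(C)(C)O4)oc12
F7 | step 5 | 2-iodobenzene-1,3,5-triol | Oc1cc(O)c(I)c(O)c1
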